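**Plan**

- Retrosynthesis first cuts the two depside C(=O)–O bonds (ring A acyl to O-4 of ring B, ring B acyl to O-4 of ring C), leaving a ring A acid and two orsellinic acid units. In ring A (C1 carboxyl-bearing, C2 methyl, C3 and C4 oxygens, C5 H, C6 methoxy) it then cuts C5–C6, C1–C2 and the C3–O bond.
- Enabling feature: C6 bears oxygen and is ortho to C1, so C1, its carboxyl carbon and C6 are the three carbons of one malonate. C2 to C5 with the C2 methyl are a 3-alkoxypentane-2,4-dione whose terminal methyl becomes C5.
- Forward: pentane-2,4-dione is oxygenated at C3 (diazo transfer, O–H insertion), converted into a β-chloro enone and joined to malonate (C1–C2). Methoxide then closes ring A, the only ring made, by Claisen acylation (C5–C6) with direct aromatization.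
- Ring A is differentiated (4-O-benzyl, 6-O-methyl) and its ester hydrolysed. The chain grows A, then A–B, then A–B–C by two mixed-anhydride esterifications onto allyl and benzyl orsellinate, and hydrogenolysis finishes.
- Stereochemistry: the target has no stereocentre. The only stereochemical element on the way, the double-bond geometry of the cyclization precursor, is erased through a common dienolate.

Key step: step 5

Assumption: the geometry of 5 and the geometry and tautomeric form of 7 are not controlled. 5 is written without a double-bond descriptor and 7 as its E enone form, since every isomer passes through the same dienolate in steps 4 and 5.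

**Route**

Step 1
Reactants: 1 pentane-2,4-dione
Product: 2 3-diazopentane-2,4-dione
Conditions: 4-acetamidobenzenesulfonyl azide, Et3N, MeCN, 0 °C to rt
Reagents that add atoms: 4-acetamidobenzenesulfonyl azide, CC(=O)Nc1ccc(cc1)S(=O)(=O)N=[N+]=[N-]
Why: Regitz diazo transfer; the acidic C3 methylene of the 1,3-diketone takes the two terminal nitrogens of the sulfonyl azide, the standard entry to 2-diazo-1,3-diketones.

Step 2
Reactants: 2 3-diazopentane-2,4-dione; 3 benzyl alcohol
Product: 4 3-(benzyloxy)pentane-2,4-dione
Conditions: Rh2(OAc)4 (1 mol %), PhH, 80 °C, slow addition of 2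
Reagents that add atoms: none
Why: The acceptor–acceptor rhodium carbenoid inserts into the O–H bond of the alcohol (oxonium ylide, then proton shift), an established route to 2-alkoxy-1,3-dicarbonyl compounds that installs the future C3 oxygen already protected.

Step 3
Reactants: 4 3-(benzyloxy)pentane-2,4-dione
Product: 5 3-(benzyloxy)-4-chloropent-3-en-2-one
Conditions: (COCl)2, DMF (cat.), CH2Cl2, 0 °C to rt
Reagents that add atoms: oxalyl chloride, O=C(Cl)C(Cl)=O
Why: Vilsmeier-type activation of the enol oxygen followed by chloride addition–elimination turns the 1,3-diketone into its vinylogous acid chloride, as is routine for β-chloro enones; the symmetry of 4 leaves no regiochemical question.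

Step 4
Reactants: 5 3-(benzyloxy)-4-chloropent-3-en-2-one; 6 dimethyl malonate
Product: 7 dimethyl 2-[(2E)-3-(benzyloxy)-4-oxopent-2-en-2-yl]propanedioate
Conditions: NaH (2.1 equiv), THF, 0 °C to rt; then cold aq NH4Cl
Reagents that add atoms: none
Why: Nucleophilic vinylic substitution (conjugate addition of sodium dimethyl malonate, then loss of chloride) on a β-chlorovinyl ketone is classical, and the second equivalent of base stores the more acidic product as its dienolate until work-up.

Step 5
Reactants: 7 dimethyl 2-[(2E)-3-(benzyloxy)-4-oxopent-2-en-2-yl]propanedioate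
Product: 9 methyl 3-(benzyloxy)-4,6-dihydroxy-2-methylbenzoate, via dioxocyclohexene carboxylate 8 (not isolated)
Conditions: NaOMe (3 equiv), MeOH, reflux; then aq HCl, 0 °C
Reagents that add atoms: none
Why: Methoxide reversibly converts 7 into its delocalized dienolate; in the minor tautomer that carries the enolate on the terminal methyl ketone, that carbon (future C5) adds to the carbonyl of the malonate ester lying cis across the C2=C3 bond (future C6), methoxide is expelled, and dione 8 tautomerizes at once to the resorcylate phenoxide. The closest known reaction type is the intramolecular Claisen (Dieckmann-type) acylation that ends the Michael–Claisen resorcylate syntheses from malonate anions and ynones or β-chlorovinyl ketones. Ring A closes in a 6-(enolendo)-exo-trig mode, the enolate C4=C5 bond lying inside the new ring and the ester C=O outside it. No stereocentre is formed, and the geometry of 7 does not matter: two ester groups sit on the same carbon, so in the alkylidenemalonate tautomer one of them faces the acetyl-bearing arm whichever way the double bond is set. The step needs C-acylation to prevail over O-acylation to a 2-pyranone; the pyranone is reopened by methoxide whereas aromatization to the deprotonated resorcylate is irreversible, so the equilibrating medium should drain the mixture into 9, with the second ester left as the C1 carboxyl.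

Step 6
Reactants: 9 methyl 3-(benzyloxy)-4,6-dihydroxy-2-methylbenzoate
Product: 10 methyl 3,4-bis(benzyloxy)-6-hydroxy-2-methylbenzoate
Conditions: BnBr (1.05 equiv), K2CO3 (1.2 equiv), acetone, reflux
Reagents that add atoms: benzyl bromide, BrCc1ccccc1
Why: Williamson etherification with one equivalent of halide selects the 4-hydroxyl, because the 6-hydroxyl is held in a hydrogen bond to the ester carbonyl, as in the standard 4-O-alkylation of orsellinates.

Step 7
Reactants: 10 methyl 3,4-bis(benzyloxy)-6-hydroxy-2-methylbenzoate
Product: 11 methyl 3,4-bis(benzyloxy)-6-methoxy-2-methylbenzoate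
Conditions: MeI (3 equiv), K2CO3 (2 equiv), DMF, 50 °C
Reagents that add atoms: iodomethane, CI
Why: With excess iodomethane in warm DMF the remaining chelated phenol undergoes Williamson O-methylation, the usual second stage after para-selective alkylation of 2,4-dihydroxybenzoates.

Step 8
Reactants: 11 methyl 3,4-bis(benzyloxy)-6-methoxy-2-methylbenzoate
Product: 12 3,4-bis(benzyloxy)-6-methoxy-2-methylbenzoic acid
Conditions: KOH (10 equiv), DMSO–H2O, 90 °C; then aq HCl, 0 °C
Reagents that add atoms: potassium hydroxide, [K+].[OH-]
Why: Saponification of the doubly ortho-substituted methyl ester needs forcing hydroxide in aqueous DMSO, conditions established for 2,6-disubstituted benzoates and harmless to the benzyl and methyl ethers.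

Step 9
Reactants: 13 orsellinic acid (2,4-dihydroxy-6-methylbenzoic acid)
Product: 14 prop-2-en-1-yl 2,4-dihydroxy-6-methylbenzoate
Conditions: allyl bromide (1.05 equiv), KHCO3 (1.1 equiv), DMF, rt
Reagents that add atoms: 3-bromoprop-1-ene, C=CCBr
Why: Bicarbonate deprotonates only the carboxylic acid, so SN2 alkylation gives the ester and leaves both phenols free, as in the usual preparation of orsellinate esters for depside work.

Step 10
Reactants: 12 3,4-bis(benzyloxy)-6-methoxy-2-methylbenzoic acid; 14 prop-2-en-1-yl 2,4-dihydroxy-6-methylbenzoate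
Product: 16 prop-2-en-1-yl 4-{[3,4-bis(benzyloxy)-6-methoxy-2-methylbenzoyl]oxy}-2-hydroxy-6-methylbenzoate, via mixed trifluoroacetic anhydride 15 (not isolated)
Conditions: (CF3CO)2O (3 equiv), toluene, rt
Reagents that add atoms: none
Why: Trifluoroacetic anhydride turns the hindered acid into mixed anhydride 15 (in equilibrium with the acylium ion favoured by the two ortho substituents), which acylates the unchelated 4-hydroxyl of 14 while the 2-hydroxyl stays hydrogen-bonded to the ester, the standard depside esterification.

Step 11
Reactants: 16 prop-2-en-1-yl 4-{[3,4-bis(benzyloxy)-6-methoxy-2-methylbenzoyl]oxy}-2-hydroxy-6-methylbenzoate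
Product: 17 4-{[3,4-bis(benzyloxy)-6-methoxy-2-methylbenzoyl]oxy}-2-hydroxy-6-methylbenzoic acid
Conditions: Pd(PPh3)4 (5 mol %), morpholine (5 equiv), THF, rt; then aq HCl
Reagents that add atoms: none
Why: The zerovalent palladium complex ionizes the allyl ester to a π-allyl species that morpholine intercepts (Tsuji–Trost deallylation), conditions that leave the benzyl ethers and the strongly hindered aryl ester untouched.

Step 12
Reactants: 13 orsellinic acid
Product: 18 benzyl 2,4-dihydroxy-6-methylbenzoate
Conditions: BnBr (1.05 equiv), KHCO3 (1.1 equiv), DMF, rt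
Reagents that add atoms: benzyl bromide, BrCc1ccccc1
Why: Carboxylate-selective SN2 alkylation under bicarbonate, as in step 9, gives the ring C unit with its carboxyl masked for the final hydrogenolysis.

Step 13
Reactants: 17 4-{[3,4-bis(benzyloxy)-6-methoxy-2-methylbenzoyl]oxy}-2-hydroxy-6-methylbenzoic acid; 18 benzyl 2,4-dihydroxy-6-methylbenzoate
Product: 20 benzyl 4-[(4-{[3,4-bis(benzyloxy)-6-methoxy-2-methylbenzoyl]oxy}-2-hydroxy-6-methylbenzoyl)oxy]-2-hydroxy-6-methylbenzoate, via mixed trifluoroacetic anhydride 19 (not isolated)
Conditions: (CF3CO)2O (3 equiv), toluene, rt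
Reagents that add atoms: none
Why: The same mixed-anhydride depside esterification joins ring B to ring C; activated acid 19 acylates the free 4-hydroxyl of 18, and the chelated ortho hydroxyls of both partners should not compete.

Step 14
Reactants: 20 benzyl 4-[(4-{[3,4-bis(benzyloxy)-6-methoxy-2-methylbenzoyl]oxy}-2-hydroxy-6-methylbenzoyl)oxy]-2-hydroxy-6-methylbenzoate
Product: 21 4-[(4-{[3,4-dihydroxy-6-methoxy-2-methylbenzoyl]oxy}-2-hydroxy-6-methylbenzoyl)oxy]-2-hydroxy-6-methylbenzoic acid (CNP0222366.0)
Conditions: H2 (1 atm), 10% Pd/C, EtOAc, rt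
Reagents that add atoms: none
Why: Catalytic hydrogenolysis cleaves the two benzyl ethers and the benzyl ester in one operation without touching the aryl esters, the usual closing step of depside syntheses.

**Compound list**

1 | pentane-2,4-dione | CC(=O)CC(C)=O | starting material
2 | 3-diazopentane-2,4-dione | CC(=O)C(=[N+]=[N-])C(C)=O | intermediate
3 | benzyl alcohol | OCc1ccccc1 | starting material
4 | 3-(benzyloxy)pentane-2,4-dione | CC(=O)C(OCc1ccccc1)C(C)=O | intermediate
5 | 3-(benzyloxy)-4-chloropent-3-en-2-one (E/Z mixture, no descriptor assigned) | CC(=O)C(OCc1ccccc1)=C(C)Cl | intermediate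
6 | dimethyl malonate | COC(=O)CC(=O)OC | starting material
7 | dimethyl 2-[(2E)-3-(benzyloxy)-4-oxopent-2-en-2-yl]propanedioate | COC(=O)C(C(=O)OC)/C(C)=C(/OCc1ccccc1)C(C)=O | intermediate
8 | methyl 3-(benzyloxy)-2-methyl-4,6-dioxocyclohex-2-ene-1-carboxylate (racemic, transient) | COC(=O)C1C(C)=C(OCc2ccccc2)C(=O)CC1=O | intermediate (not isolated)
9 | methyl 3-(benzyloxy)-4,6-dihydroxy-2-methylbenzoate | COC(=O)c1c(C)c(OCc2ccccc2)c(O)cc1O | intermediate
10 | methyl 3,4-bis(benzyloxy)-6-hydroxy-2-methylbenzoate | COC(=O)c1c(C)c(OCc2ccccc2)c(OCc2ccccc2)cc1O | intermediate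
11 | methyl 3,4-bis(benzyloxy)-6-methoxy-2-methylbenzoate | COC(=O)c1c(C)c(OCc2ccccc2)c(OCc2ccccc2)cc1OC | intermediate
12 | 3,4-bis(benzyloxy)-6-methoxy-2-methylbenzoic acid | OC(=O)c1c(C)c(OCc2ccccc2)c(OCc2ccccc2)cc1OC | intermediate
13 | orsellinic acid (2,4-dihydroxy-6-methylbenzoic acid) | Cc1cc(O)cc(O)c1C(=O)O | starting material
14 | prop-2-en-1-yl 2,4-dihydroxy-6-methylbenzoate | C=CCOC(=O)c1c(C)cc(O)cc1O | intermediate
15 | 3,4-bis(benzyloxy)-6-methoxy-2-methylbenzoic trifluoroacetic anhydride | COc1cc(OCc2ccccc2)c(OCc2ccccc2)c(C)c1C(=O)OC(=O)C(F)(F)F | intermediate (not isolated)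
16 | prop-2-en-1-yl 4-{[3,4-bis(benzyloxy)-6-methoxy-2-methylbenzoyl]oxy}-2-hydroxy-6-methylbenzoate | COc1cc(OCc2ccccc2)c(OCc2ccccc2)c(C)c1C(=O)Oc1cc(C)c(C(=O)OCC=C)c(O)c1 | intermediate
17 | 4-{[3,4-bis(benzyloxy)-6-methoxy-2-methylbenzoyl]oxy}-2-hydroxy-6-methylbenzoic acid | COc1cc(OCc2ccccc2)c(OCc2ccccc2)c(C)c1C(=O)Oc1cc(C)c(C(=O)O)c(O)c1 | intermediate
18 | benzyl 2,4-dihydroxy-6-methylbenzoate | Cc1cc(O)cc(O)c1C(=O)OCc1ccccc1 | intermediate
19 | 4-{[3,4-bis(benzyloxy)-6-methoxy-2-methylbenzoyl]oxy}-2-hydroxy-6-methylbenzoic trifluoroacetic anhydride | COc1cc(OCc2ccccc2)c(OCc2ccccc2)c(C)c1C(=O)Oc1cc(C)c(C(=O)OC(=O)C(F)(F)F)c(O)c1 | intermediate (not isolated)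
20 | benzyl 4-[(4-{[3,4-bis(benzyloxy)-6-methoxy-2-methylbenzoyl]oxy}-2-hydroxy-6-methylbenzoyl)oxy]-2-hydroxy-6-methylbenzoate | COc1cc(OCc2ccccc2)c(OCc2ccccc2)c(C)c1C(=O)Oc1cc(C)c(C(=O)Oc2cc(C)c(C(=O)OCc3ccccc3)c(O)c2)c(O)c1 | intermediate
21 | 4-[(4-{[3,4-dihydroxy-6-methoxy-2-methylbenzoyl]oxy}-2-hydroxy-6-methylbenzoyl)oxy]-2-hydroxy-6-methylbenzoic acid (CNP0222366.0) | COc1cc(O)c(O)c(C)c1C(=O)Oc1cc(C)c(C(=O)Oc2cc(C)c(C(=O)O)c(O)c2)c(O)c1 | target

**Count and risks**

Total steps: 14. Longest linear sequence: 12 steps (steps 1 to 8, 10, 11, 13, 14).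

Step 5 (ring A closure). The dienolate may rest unchanged, or methoxide may cleave the acetyl group by retro-Claisen fragmentation, since the departing carbanion is a vinylogous malonate; either process starves the C-acylation. The fallback gives up building the ring and oxygenates a ready-made orsellinate instead. It sets out from orsellinic acid 13. Esterification with iodomethane and KHCO3 in DMF should give methyl 2,4-dihydroxy-6-methylbenzoate F1. Elbs persulfate oxidation (K2S2O8, aqueous NaOH, 10 to 20 °C) is expected to place oxygen para to the 2-hydroxyl, the only free para position, as potassium 2,4-dihydroxy-5-(methoxycarbonyl)-6-methylphenyl sulfate F2. Warm dilute HCl hydrolyses F2 without isolation to methyl 2,4,5-trihydroxy-6-methylbenzoate F3. Benzylation of the two unchelated hydroxyls (BnBr, K2CO3, acetone) comes back to the route at 10.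

Step 4 (malonate addition–elimination). Addition to the fully substituted β-carbon, deactivated by the neighbouring benzyloxy group, may be slow enough for attack at the carbonyl and deacylation to take over. The fallback moves to the dihydro oxidation level, where the acceptor carries only one β-substituent. It sets out from 4. Mono-reduction (NaBH4, 0.3 equiv, MeOH, −20 °C) should give 3-(benzyloxy)-4-hydroxypentan-2-one F4, and acid-catalysed dehydration (p-TsOH cat., toluene, reflux) 3-(benzyloxy)pent-3-en-2-one F5. Dimethyl malonate 6 with NaOMe in refluxing MeOH adds in Michael fashion to give dimethyl 2-[3-(benzyloxy)-4-oxopentan-2-yl]propanedioate F6. F6 closes in the same pot, by the same C5–C6 Claisen acylation, to methyl 3-(benzyloxy)-2-methyl-4,6-dioxocyclohexane-1-carboxylate F7. Dehydrogenation with DDQ in dioxane aromatizes F7 and comes back to the route at 9.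

Step 8 (hydrolysis of the hindered ester). Hydroxide attack at the carbonyl flanked by the methyl and methoxy groups may stay incomplete under conditions the rest of the molecule tolerates. The fallback replaces acyl substitution by a redox detour. It sets out from 11. LiAlH4 in refluxing THF should give [3,4-bis(benzyloxy)-6-methoxy-2-methylphenyl]methanol F8, and MnO2 in CH2Cl2 then 3,4-bis(benzyloxy)-6-methoxy-2-methylbenzaldehyde F9. Pinnick oxidation (NaClO2, NaH2PO4, 2-methylbut-2-ene, t-BuOH–H2O) comes back to the route at 12.

**Further compounds**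

F1 | step 5 | methyl 2,4-dihydroxy-6-methylbenzoate | COC(=O)c1c(C)cc(O)cc1O
F2 | step 5 | potassium 2,4-dihydroxy-5-(methoxycarbonyl)-6-methylphenyl sulfate | COC(=O)c1c(C)c(OS(=O)(=O)[O-])c(O)cc1O.[K+]
F3 | step 5 | methyl 2,4,5-trihydroxy-6-methylbenzoate | COC(=O)c1c(C)c(O)c(O)cc1O
F4 | step 4 | 3-(benzyloxy)-4-hydroxypentan-2-one (mixture of diastereomers) | CC(O)C(OCc1ccccc1)C(C)=O
F5 | step 4 | 3-(benzyloxy)pent-3-en-2-one (E/Z mixture) | CC=C(OCc1ccccc1)C(C)=O
F6 | step 4 | dimethyl 2-[3-(benzyloxy)-4-oxopentan-2-yl]propanedioate (mixture of diastereomers) | COC(=O)C(C(=O)OC)C(C)C(OCc1ccccc1)C(C)=O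
F7 | step 4 | methyl 3-(benzyloxy)-2-methyl-4,6-dioxocyclohexane-1-carboxylate (mixture of diastereomers) | COC(=O)C1C(C)C(OCc2ccccc2)C(=O)CC1=O
F8 | step 8 | [3,4-bis(benzyloxy)-6-methoxy-2-methylphenyl]methanol | COc1cc(OCc2ccccc2)c(OCc2ccccc2)c(C)c1CO
F9 | step 8 | 3,4-bis(benzyloxy)-6-methoxy-2-methylbenzaldehyde | COc1cc(OCc2ccccc2)c(OCc2ccccc2)c(C)c1C=O
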